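The constants used here were set for the occasion; what happens was integrated by code.

Early in spring, D and Q stand near their charges and Z is just starting to fill. What is to be found?

| flask | D | Q | time |
|---|---|---|---|
| spring | 1.0 mM | 1.20 mM | 50 s |
| summer | 3.0 mM | 1.20 mM | 50 s |
| winter | 10 mM | 1.20 mM | 50 s |
| dusk | 25 mM | 1.20 mM | 50 s |

- [Z] at the end for spring, summer, winter, dusk, in this order
- the shape of the row from first to last (rises all the way / falls all the way / rises, then falls / falls, then rises / hardly changes)

- percent here means D units held: one D.D.Q counts as two
- "hardly changes" means that all values lie within two and a half points (for a concentration: within two and a half percent of the largest)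
- run time (spring): 50 s

    D + Q → D.Q (k1 = 11.3 L mol⁻¹ s⁻¹)
    D.Q → Z (k2 = 0.414 s⁻¹)
    D + D.Q → D.D.Q (k3 = 28.2 L mol⁻¹ s⁻¹)
    Z → L (k4 = 0.201 s⁻¹)

How long does Z remember its past? Not long. By the path to L alone, its half-life in spring is 3.4 s, far shorter than the run of 50 s. D.Q is quicker still, at 1.7 s by the path to Z alone.

So where does Z stand at the end? Near the level where making equals using. I reckon this by hand for spring, and no further.

Which D and Q go in? The ones at the end, and those are unknown, so I go round. At the charges, the meeting of D and Q would use 0.678 mM over the run. That is too much, since both fall. With half of that taken off each, as a mean, my reckoning gives 0.322 mM. That is too little. Going round once more gives 0.493 mM. The rounds close in, so I take their mean, 0.407 mM. My reckoning leaves D at 0.593 mM and Q at 0.793 mM, with the side path to D.D.Q not yet counted.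

Does the side path to D.D.Q matter? A little, in spring. As charged, its half-life for D.Q is 25 s, much longer than that of the path to Z. At my end D, the share of D.Q going on to Z is 96.1%.

Then the follow level, the meeting rate of D and Q times that share, over the rate constant of Z's loss, is 0.0254 mM. This is a quasi-steady state.

And the weak spot? The feed is falling and Z trails it, so I expect Z a little above that level.

The forecast gives 0.028 mM, 0.039 mM, 0.0059 mM and 9.000 × 10⁻⁵ mM, with the shape "rises, then falls". Of the last value it says: “dusk is essentially the tail of Z's own decay”. My 0.0254 mM for spring stands below its 0.028 mM.

The simulation gives 0.0272 mM, 0.0384 mM, 0.00592 mM and 9.65 × 10⁻⁵ mM, with the shape "rises, then falls".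

In spring, Z stands above my 0.0254 mM, and making over using, 0.919 at the end, shows it still falling. In summer, the follow level from that flask's end D and Q is 0.0313 mM, again below the flask's 0.0384 mM. The path from Z to L has the largest single effect on the dusk value: run without that path, dusk ends at 0.457 mM, not 9.65 × 10⁻⁵ mM.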